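(All constants come from no measurement, and the outcome is calculated.)

**Early times.** In the first seconds of this flask the solid substrate dissolves into starting material, while the fed partner begins to react with both the starting material and the second substrate.

    starting material + partner ⇌ target (K1 = 0.31 M⁻¹, k1 = 0.091 M⁻¹ s⁻¹)
    second substrate + partner ⇌ second product (K2 = 25 M⁻¹, k2 = 0.050 M⁻¹ s⁻¹)
    solid substrate ⇌ starting material, rate k3*(cs3 - [starting material]) while solid is left; crystals form when [starting material] > cs3 (cs3 = 0.13 M, k3 = 0.31 s⁻¹)

solid substrate 0.16 M; partner 0.192 M (fed, over 4.0 min); second substrate 0.0320 M; time 5.0 h; the fed solution adds 0.10 times the starting volume

- amounts are per litre of the starting volume; all of the dose is in the solution fed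
- solid substrate is a solid; its amount is given per volume of the solution
- at the start none of the solid substrate is in solution
- what has only dissolved of solid substrate counts as not reacted
- the reaction counts as stopped when no species that holds the solid substrate changes by six tenths of a point or more over the second half of the time
- run time (flask): 5.0 h

1. why nothing more happens at 5.0 h, or that something still does (for what has run out or reacted, a solid counts together with what of it has only dissolved) (it is still moving / forward and back rates have come level / all of the solid substrate has reacted / the partner has run out first)
2. part of the solid substrate that has turned into other species by 5.0 h (what has only dissolved does not count)
3. the target standing at 5.0 h, as a percentage of the solid substrate charged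

**Frozen partner.** Once the feed is in, the volume has grown by the fraction 0.10. As a first guess, we let the whole charge of second substrate bind partner, which leaves 0.145 M free. At that level, the forward lag of the second step (the pseudo-first-order time constant, the reciprocal of rate constant times free partner) is 2.29 min. This and the same lag of the first step, 1.26 min, are far shorter than the 5.0 h run , so we expect forward and back rates to have come level in both steps.

**Target ratio.** When the first step's forward and back rates are level, target over dissolved starting material equals its equilibrium constant times free partner, which gives 0.0451. This target ratio is what we carry forward.

**Pinned solution.** While solid stands, dissolved starting material stays at its solubility of 0.13 M, so the target stands at 0.005862 M. Our guess left out this draw on the partner, but it also counted as bound the 0.006275 M of second substrate that we reckon stays unbound, and the two errors nearly offset. Solution and target together take up 0.149 M per starting litre, less than the 0.16 M charged, so solid remains. The target then comes to 4.03% of the solid substrate charged. The second product holds none of the solid substrate, so conversion is the same figure.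

**Forecast and result.** The forecast says that forward and back rates have come level, with conversion 4.04% and target 4.04%, the second substrate “leaving about 0.146 M free”. The simulation says that forward and back rates have come level, with conversion 4.04% and target 4.04%.

**What stands.** The relaxation half-life of the first step at 5.00 h is 0.0363 min, short against the 5.0 h run, and in this flask target over starting material reads 0.0452 against our ratio of 0.0451. In the neighbour flask with 0.77 M of partner, the same subtraction gives a rough 0.671 M free and a ratio of 0.208; its solid substrate stands at 0%, so we reckon the target's share of the charge as ratio over one plus ratio, 17.2%, and that flask gives 16.7%.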